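## Retrosynthetic overview
1. The aromatic ring is bought as a quinone, so only the pyran ring is built. It closes last, at O1–C8a, by stereoretentive cyclodehydration of hydroquinone carbinol 8, and the C2–O bond is never broken.
2. C4–C4a is the key bond. It forms by light-driven deborylative radical C–H alkylation of trimethylbenzoquinone with the primary boronate made from the vinyl group of (R)-geranyllinalool 5.
3. C5'–C6' forms by α,α'-selective allyl–allyl coupling of geranylbarium with (R,E)-8-bromolinalool 3.
4. (R)-(−)-Linalool supplies C2 with its O, CH3, C3–C4 and C1'–C5'. The 3'E geometry comes from E-selective SeO2 oxidation, and the 7'E geometry is bought in geranyl chloride.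

Assumption: natural (R)-(−)-linalool (ho-wood/ho-leaf grade, ≥97% ee) is used, and the product ee equals the ee of that lot.

## Route

**Step 1**
Reactants: 1, (R)-(−)-linalool
Product: 2, (2E,6R)-2,6-dimethylocta-2,7-diene-1,6-diol [(R,E)-8-hydroxylinalool]
Conditions: SeO2 (0.3 equiv), t-BuOOH (2.5 equiv), salicylic acid (0.1 equiv), CH2Cl2, 0 °C→rt. Then NaBH4, MeOH, 0 °C, which returns over-oxidised enal to 2.
Reagents that add atoms: tert-butyl hydroperoxide CC(C)(C)OO with selenium dioxide O=[Se]=O (one O)
Why: In this Sharpless–Umbreit allylic oxidation (ene, then [2,3]-sigmatropic shift), SeO2 attacks only the electron-rich trisubstituted alkene and oxidises its E-methyl, leaving the vinyl group and the stereocenter untouched.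

**Step 2**
Reactants: 2
Product: 3, (3R,6E)-8-bromo-3,7-dimethylocta-1,6-dien-3-ol
Conditions: MsCl (1.05 equiv), Et3N, THF, −45 °C. Then LiBr (4 equiv), 0 °C, 1 h. Use the same day.
Reagents that add atoms: lithium bromide [Li+].[Br-]
Why: Only the primary allylic alcohol is mesylated at −45 °C, and SN2 displacement by bromide proceeds without allylic transposition, so the E-alkene and the tertiary carbinol are preserved.

**Step 3**
Reactants: 3; 4, (E)-geranyl chloride (2.5 equiv)
Product: 5, (3R,6E,10E)-3,7,11,15-tetramethylhexadeca-1,6,10,14-tetraen-3-ol [(R)-geranyllinalool]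
Conditions: BaI2 and lithium biphenylide (2 equiv per Ba), THF, rt (active Ba). Add 4 at −78 °C, 30 min. Then add 3 at −78 °C, 2 h. Quench with aq NH4Cl.
Reagents that add atoms: none
Why: In Yamamoto-type cross-coupling, allylbarium reagents hold their E geometry at −78 °C and react α,α' with allylic bromides to give the linear 1,5-diene, while the first equivalent only deprotonates the tertiary OH.

**Step 4**
Reactants: 5
Product: 6, 2-{(3S,6E,10E)-3-[(1,3,2-benzodioxaborol-2-yl)oxy]-3,7,11,15-tetramethylhexadeca-6,10,14-trien-1-yl}-1,3,2-benzodioxaborole. Geometry is unchanged; the descriptor reads S only because B ranks below C. Not isolated.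
Conditions: catecholborane (1.1 equiv), THF, 0 °C, then purge H2 with Ar. Add RhCl(PPh3)3 (1 mol %) and catecholborane (1.2 equiv), rt, 1 h. Add t-BuOH (0.3 equiv) to destroy excess hydride.
Reagents that add atoms: catecholborane [H]B1Oc2ccccc2O1 (two Bcat units)
Why: Rh-catalysed (Männig–Nöth) hydroboration is anti-Markovnikov and strongly selective for the monosubstituted alkene over the three trisubstituted ones, and prior O-borylation masks the carbinol.

**Step 5**
Reactants: 6 (same flask); 7, 2,3,5-trimethyl-1,4-benzoquinone (2.0 equiv)
Product: 8, 2-[(3R,6E,10E)-3-hydroxy-3,7,11,15-tetramethylhexadeca-6,10,14-trien-1-yl]-3,5,6-trimethylbenzene-1,4-diol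
Conditions: zinc tetraphenylporphyrin (ZnTPP, 1 mol %), THF (0.3 M in 6), freeze–pump–thaw, 590 nm LEDs, 15 °C, 2–4 h. Then MeOH and an aq Na2S2O4 wash under N2, followed by a short deoxygenated silica plug.
Reagents that add atoms: none (work-up replaces O–B by O–H)
Why: Proposed new method: at 590 nm only ZnTPP absorbs, and its 1.6 eV triplet cannot sensitise the quinone or the alkenes, so Paternò–Büchi addition, allylic H-abstraction and E/Z scrambling by excited quinone are avoided; ZnTPP* (about −0.8 to −1.25 V) reduces 7 (about −0.75 V vs SCE), the semiquinone oxygen attacks the Lewis-acidic Bcat boron of 6 (homolytic substitution, SH2) and expels the primary C4 radical, which makes the escaped charge separation irreversible; ZnTPP•+ (+0.8 V, well below the roughly 1.8 V or more needed to oxidise a trisubstituted alkene) is reduced back by the resulting aryloxide, giving a second SH2-competent aryloxyl; the nucleophilic primary radical adds to the only unsubstituted ring carbon of 7 (estimated ≥10^5–10^6 s⁻¹ at 0.6 M, against about 10^3–10^4 s⁻¹ for 6-exo closure or 1,5-H shift), and the adduct enoxyl radical takes Bcat from another molecule of 6, so the process is a chain and a low quantum yield is acceptable; the O-boryl dienone then enolises to the hydroquinone, and the stereocenter, two atoms from the radical and O-borylated, cannot change. The closest known reaction types are the O2-initiated radical-chain reductive alkylation of quinones by trialkylboranes and B-alkylcatecholboranes, nitroxide-triggered radical release from B-alkylcatecholboranes, and Lewis-acid-coupled porphyrin→quinone photoinduced electron transfer; the new element is using that electron transfer to drive the alkylation, on a trisubstituted quinone with a polyene substrate carrying a borate-masked tertiary carbinol.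

**Step 6**
Reactants: 8 (used directly)
Product: 9, (2R,3'E,7'E)-α-tocotrienol (target)
Conditions: p-TsOH·H2O (5 mol %), 4 Å MS, degassed toluene, 60 °C, 1–2 h, Ar
Reagents that add atoms: none (loss of H2O)
Why: In this classical vitamin E chroman cyclodehydration, the carbinol oxygen adds to the protonated keto tautomer of the electron-rich hydroquinone and the ring oxygen leaves as water, so C2–O stays intact and (R) is retained.

## Compound list
1 | (R)-(−)-linalool | CC(C)=CCC[C@@](C)(O)C=C | starting material
2 | (2E,6R)-2,6-dimethylocta-2,7-diene-1,6-diol | OC/C(C)=C/CC[C@@](C)(O)C=C | intermediate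
3 | (3R,6E)-8-bromo-3,7-dimethylocta-1,6-dien-3-ol | BrC/C(C)=C/CC[C@@](C)(O)C=C | intermediate
4 | (E)-geranyl chloride | CC(C)=CCC/C(C)=C/CCl | starting material
5 | (3R,6E,10E)-geranyllinalool | CC(C)=CCC/C(C)=C/CC/C(C)=C/CC[C@@](C)(O)C=C | intermediate
6 | C1-Bcat / O-Bcat bis(catecholboryl) derivative of 5 | CC(C)=CCC/C(C)=C/CC/C(C)=C/CC[C@@](C)(OB1Oc2ccccc2O1)CCB1Oc2ccccc2O1 | intermediate (not isolated)
7 | 2,3,5-trimethyl-1,4-benzoquinone | CC1=CC(=O)C(C)=C(C)C1=O | starting material
8 | (3R,6E,10E)-hydroxyalkyl trimethylhydroquinone | CC(C)=CCC/C(C)=C/CC/C(C)=C/CC[C@@](C)(O)CCc1c(C)c(O)c(C)c(C)c1O | intermediate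
9 | (2R,3'E,7'E)-α-tocotrienol | CC(C)=CCC/C(C)=C/CC/C(C)=C/CC[C@]1(C)CCc2c(C)c(O)c(C)c(C)c2O1 | target

## Summary
Total step count: 6. Steps 4 and 5 share one flask, and 8 is carried forward after only a plug filtration.
Longest linear sequence: 6 (1→2→3→5→6→8→9).

Steps most likely to fail:
1. **Step 5 (proposed new step).**
   - Risks: O-alkylation instead of C-alkylation, short chains, or redistribution of 6 into an SH2-inert 1,2-oxaborolane.
   - Fallback (known chemistry, +2 steps in the main line): hydroborate 5 with 9-BBN-H (2.2 equiv). Run a B-alkyl Suzuki–Miyaura coupling with 1-bromo-2,5-dimethoxy-3,4,6-trimethylbenzene (Pd/SPhos, K3PO4, THF/H2O). Then carry out CAN oxidative demethylation to the quinone, reduce with Na2S2O4 to 8, and continue with Step 6.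
2. **Step 3.**
   - Risks: α/γ or E/Z erosion, Wurtz homocoupling, or 5-exo SN2' closure of the alkoxide onto the allylic bromide.
   - Fallback (+1 step in the main line, plus sulfone preparation): Biellmann sulfone coupling. Alkylate lithiated geranyl p-tolyl sulfone (2.1 equiv) with 3. Then desulfonylate reductively with PdCl2(dppp)/LiHBEt3, which preserves alkene position and geometry.
3. **Step 6.**
   - Risks: partial ionisation of the tertiary carbinol, which erodes ee, or proton-initiated cyclisation of the triene.
   - Fallback: oxidise crude 8 (air or Ag2O) to the stable hydroxy-quinone and purify it. Then close the ring at the quinone oxidation level through its cyclic hemiketal (8a-hydroxychromanone), and reduce that in situ at rt with ascorbic acid or SnCl2 in dilute ethanolic HCl. This avoids hot sulfonic acid.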